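**An impossible slope.** Reading an order in reagent from these runs was impossible, because none of them changed its charge. A tangent at the level asked also drowned in a scatter of 1 percentage point. So I bracketed the order in free catalyst, which the south run varies.

| setting | west | south-west | south | flask |
|---|---|---|---|---|
| left-handed substrate | 0.10 M | 0.40 M | 0.20 M | 0.20 M |
| right-handed substrate | 0.10 M | 0.40 M | 0.20 M | 0.20 M |
| reagent | 0.24 M | 0.24 M | 0.24 M | 0.240 M |
| free catalyst | 0.16 mM | 0.16 mM | 0.32 mM | 0.16 mM |
| impurity | 34 µM | 34 µM | 34 µM | 34 µM |
| remark | run made earlier | run made earlier | run made earlier |  |

| run | time / min | left-handed product / % |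
|---|---|---|
| west | 0.833 | 0.7 |
| west | 2.50 | 0.3 |
| west | 4.00 | 2.8 |
| west | 6.00 | 4.4 |
| west | 10.0 | 6.2 |
| west | 12.0 | 8.1 |
| west | 15.0 | 8.8 |
| south-west | 1.33 | 0.6 |
| south-west | 2.00 | 1.9 |
| south-west | 3.00 | 4.3 |
| south-west | 4.00 | 4.5 |
| south-west | 6.00 | 3.5 |
| south-west | 10.0 | 6.9 |
| south-west | 15.0 | 9.2 |
| south | 1.33 | 2.5 |
| south | 4.00 | 7.2 |
| south | 8.00 | 12.1 |
| south | 10.0 | 12.7 |
| south | 15.0 | 15.9 |

(each reading ± 1 percentage point)

- free catalyst is single-handed; left-handed substrate and right-handed substrate are mirror images of each other, charged as a racemate, each of them at the stated concentration
- on the list of suspects stand: reagent + free catalyst + left-handed substrate -> free catalyst + left-handed product; reagent + free catalyst + right-handed substrate -> free catalyst + right-handed product; 2 reagent -> self-condensation product; free catalyst + impurity -> spent catalyst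
- no earlier run changes the charge of reagent; that part of a forecast is a guess

* apparent order in reagent when 10% of the left-handed substrate and right-handed substrate together are converted (percent change of the rate of making left-handed product for one percent more reagent charged)
* apparent order in free catalyst when 10% of the left-handed substrate and right-handed substrate together are converted (percent change of the rate of making left-handed product for one percent more free catalyst charged)

**Lower bound.** Suppose c(reagent) stood still and the impurity removed catalyst one for one. The order would then be 1.27, the poison factor, charged catalyst over charged catalyst less impurity.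

**Tightened bracket.** A common level of left-handed product gave me mean rates, not tangents. The west and south-west runs averaged 9.00% left-handed product after 15.0 min, and the south run passed that level after about 5.47 min. So the mean rate rose 2.74 times, more than the 2.27 times of the working catalyst. I read the surplus as mean c(reagent) kept by arriving sooner, an order of 0.231 on working catalyst. I assumed that this loss stood at the level asked between one and two times its mean, so I put the order between 1.56 and 1.86, as readings with their scatter.

**The forecast.** It said 1.1 in reagent and 1.3 in free catalyst, “slightly higher going by the data”. Its catalyst figure lay lower than my bracket.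

**The flask.** It gave 1.2 in reagent and 1.7 in free catalyst, which is less than my top and more than my bottom.

    reagent + free catalyst + left-handed substrate → free catalyst + left-handed product (k = 9.20 L² mol⁻² s⁻¹)
    reagent + free catalyst + right-handed substrate → free catalyst + right-handed product (k = 0.970 L² mol⁻² s⁻¹)
    2 reagent → self-condensation product (k = 8.40 × 10⁻⁴ L mol⁻¹ s⁻¹)
    free catalyst + impurity → spent catalyst (k = 2900 L mol⁻¹ s⁻¹)

**The reason.** The same flask without self-condensation gives 1.3, close to the poison factor, so the loss of reagent to self-condensation product supplies part of the order, 0.407. The same flask without impurity, whose poison factor is one, gives 1.3, so the loss of free catalyst to impurity supplies another part, 0.426. Multiplied by 1.27, that 1.3 makes 1.59, against 1.7 in the flask.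

The readings are simulated from invented constants.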